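## Retrosynthetic overview

1. The target comes from a monocyclic seco-core by end-game steps only: stearoylation of the C3 alcohol, reduction of a C16 enone with an (S)-oxazaborolidine catalyst, and oxidation of the C1 allylic alcohol to the Z-enal. C17–C24 arrive by acyl substitution with lithiated geranyl phenyl sulfone.
2. The seco-core comes from a bicyclic 8,9-epoxy-3-ol in one flask: epoxide opening, 1,2-methyl shift (C10 to C9), 1,2-hydride shift (C5 to C10), then Grob scission of ring A (C3–C4).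
3. The bicyclic epoxide comes from an acyclic C20 epoxy-triene ester by epoxide-initiated cation–olefin bicyclization (rings A and B closed together), equilibration to the C8=C9 olefin, and epoxidation.
4. The acyclic precursor comes from (2E,6E)-farnesyl bromide by C2 homologation, Wittig olefination, terminal SeO2 hydroxylation and Sharpless epoxidation with the D-tartrate.
5. Ring order: ring A and ring B form together; ring A is then cleaved, so ring B becomes the cyclohexane of the target.

Numbering used: monocyclic compounds carry iridal locants (C1 aldehyde carbon, C2=C7 exocyclic olefin, C3 carbinol of the propyl arm, ring C6–C11, side chain C12–C24); bicyclic compounds carry drimane locants (C3 carbinol, C4, C5/C10 ring fusion, C8/C9, C10 angular methyl).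

## Route

Step 1
Reactants: 1 (2E,6E)-farnesyl bromide; 2 acetaldehyde N,N-dimethylhydrazone
Product: 4 (4E,8E)-5,9,13-trimethyltetradeca-4,8,12-trienal, via farnesylacetaldehyde dimethylhydrazone 3 (not isolated)
Conditions: 2, LiN(iPr)2, THF, 0 °C; add 1, −78 → 0 °C; then sat. aq. oxalic acid, Et2O, 25 °C
Reagents that add atoms: water, O
Why: Corey–Enders alkylation of the lithiated hydrazone is a direct SN2 at the primary allylic bromide that leaves both E-olefins untouched, and mild acid hydrolysis releases the two-carbon-homologated aldehyde.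

Step 2
Reactants: 4 (4E,8E)-5,9,13-trimethyltetradeca-4,8,12-trienal; 5 ethyl 2-(triphenylphosphoranylidene)propanoate
Product: 6 ethyl (2E,6E,10E)-2,7,11,15-tetramethylhexadeca-2,6,10,14-tetraenoate
Conditions: PhMe, 80 °C
Reagents that add atoms: none
Why: Wittig olefination with the α-methyl stabilized ylide gives the (E)-trisubstituted enoate (C14=C15 of the target) with high selectivity.

Step 3
Reactants: 6 ethyl (2E,6E,10E)-2,7,11,15-tetramethylhexadeca-2,6,10,14-tetraenoate
Product: 7 ethyl (2E,6E,10E,14E)-16-hydroxy-2,7,11,15-tetramethylhexadeca-2,6,10,14-tetraenoate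
Conditions: SeO2 (0.3 equiv), t-BuOOH (3 equiv), salicylic acid (0.1 equiv), CH2Cl2, 0 → 25 °C, stopped at partial conversion with recycling of 6
Reagents that add atoms: tert-butyl hydroperoxide, CC(C)(C)OO
Why: SeO2/t-BuOOH allylic hydroxylation (ene reaction then [2,3]-shift) picks the (E)-methyl of the exposed terminal trisubstituted olefin, while the enoate olefin is deactivated and the internal olefins react more slowly.

Step 4
Reactants: 7 ethyl (2E,6E,10E,14E)-16-hydroxy-2,7,11,15-tetramethylhexadeca-2,6,10,14-tetraenoate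
Product: 8 ethyl (2E,6E,10E)-13-[(2R,3R)-3-(hydroxymethyl)-3-methyloxiran-2-yl]-2,7,11-trimethyltrideca-2,6,10-trienoate
Conditions: Ti(OiPr)4 (10 mol %), D-(−)-diethyl tartrate (12 mol %), t-BuOOH, 4 Å MS, CH2Cl2, −20 °C
Reagents that add atoms: tert-butyl hydroperoxide, CC(C)(C)OO
Why: Sharpless asymmetric epoxidation with the D-tartrate delivers oxygen to the face that gives the (2R,3R)-oxirane, and this single event fixes the absolute configuration of all three ring stereocentres made later.

Step 5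
Reactants: 8 ethyl (2E,6E,10E)-13-[(2R,3R)-3-(hydroxymethyl)-3-methyloxiran-2-yl]-2,7,11-trimethyltrideca-2,6,10-trienoate
Product: 9 tert-butyldiphenylsilyl ether of 8
Conditions: t-BuPh2SiCl, imidazole, DMF, 0 → 25 °C
Reagents that add atoms: tert-butylchlorodiphenylsilane, CC(C)(C)[Si](Cl)(c1ccccc1)c1ccccc1
Why: standard silylation of the primary alcohol gives a bulky, weakly donating ether that does not take part in epoxide opening (an ester would) and is a poor electron donor in the later fragmentation.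

Step 6
Reactants: 9 tert-butyldiphenylsilyl ether of 8
Product: 11 ethyl (2E)-5-[(4aS,5S,6R,8aR)-5-{[tert-butyl(diphenyl)silyl]oxymethyl}-6-hydroxy-2,5,8a-trimethyl-3,4,4a,5,6,7,8,8a-octahydronaphthalen-1-yl]-2-methylpent-2-enoate, via exocyclic olefin isomer 10 (not isolated)
Conditions: MeAlCl2 (3 equiv), CH2Cl2, −78 °C; aq. work-up; crude olefins, I2 (10 mol %), PhMe, 25 °C
Reagents that add atoms: none
Why: epoxide-initiated cation–olefin bicyclization (chair–chair, anti addition across both E-olefins) transfers the oxirane configuration to C3, C4, C5 and C10 of a trans-decalin with 3-OH and CH2OSi equatorial, the electron-poor enoate olefin cannot close a third ring, and HI formed from I2 equilibrates the kinetic olefins to the tetrasubstituted C8=C9 isomer, the thermodynamic one in 9-alkyl drimane and labdane systems.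

Step 7
Reactants: 11 tetrasubstituted-olefin decalin (octahydronaphthalene named in step 6)
Product: 12 8,9-epoxide of 11 with the oxirane oxygen on the face opposite the C10 methyl (drimane locants 3R,4S,5R,8S,9R,10R)
Conditions: DMDO (C3H6O2, 1.1 equiv), acetone, −30 → 0 °C
Reagents that add atoms: dimethyldioxirane, CC1(C)OO1
Why: electrophilic epoxidation occurs only at the electron-rich tetrasubstituted olefin (the enoate is inert) and anti to the angular methyl, under neutral conditions that keep the acid-labile epoxide intact.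

Step 8
Reactants: 12 8,9-epoxide of 11
Product: 14 ethyl (2E)-5-[(1R,2S,6S)-5-[(2Z)-1-{[tert-butyl(diphenyl)silyl]oxy}propan-2-ylidene]-2-hydroxy-6-(3-hydroxypropyl)-1,2-dimethylcyclohexyl]-2-methylpent-2-enoate, via seco-aldehyde 13 (not isolated)
Conditions: BF3·OEt2 (1.2 equiv), CH2Cl2, −78 °C, 10 min; Et3N; then NaBH4, MeOH, −78 → 0 °C
Reagents that add atoms: none
Why: Proposed new method: BF3 ionizes the epoxide at C9 with concerted anti-periplanar 1,2-shift of the axial C10 methyl (this sets iridal C11 and leaves the oxygen on C8 with retention as the C10 carbinol), a suprafacial 1,2-hydride shift from C5 to C10 sets C6 and places the cation at C5, γ to the free C3 hydroxyl, where Grob-type (retro-Prins) scission of C3–C4 releases the aldehyde and the tetrasubstituted C2=C7 olefin, a chair-like fragmentation placing the formerly equatorial CH2OSi cis to C6, and the cold amine quench followed by NaBH4 reduces the aldehyde before it can re-close by a Prins reaction; the closest known chemistry is the BF3-induced backbone (Westphalen-type) rearrangement of steroid and drimane epoxides and olefins by 1,2-hydride and 1,2-methyl shifts, and the acid-induced fragmentation of 2,2-disubstituted 1,3-diols through γ-hydroxy cations.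

Step 9
Reactants: 15 geranyl bromide; 16 sodium benzenesulfinate
Product: 17 geranyl phenyl sulfone
Conditions: PhSO2Na, DMF, 25 °C
Reagents that add atoms: none
Why: S-alkylation of the sulfinate by SN2 at the primary allylic bromide gives the sulfone with the E-olefin intact.

Step 10
Reactants: 14 seco-diol ester (cyclohexane named in step 8); 17 geranyl phenyl sulfone
Product: 19 (3E,7E)-1-[(1R,2S,6S)-5-[(2Z)-1-{[tert-butyl(diphenyl)silyl]oxy}propan-2-ylidene]-2-hydroxy-6-(3-hydroxypropyl)-1,2-dimethylcyclohexyl]-4,8,12-trimethyl-6-(phenylsulfonyl)trideca-3,7,11-trien-5-one (C17 epimers), via Weinreb amide 18 (not isolated)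
Conditions: MeNH(OMe)·HCl, n-BuLi, THF, −78 → −10 °C; then 17/n-BuLi (THF, −78 °C), −78 → 0 °C; aq. NH4Cl
Reagents that add atoms: none
Why: the ester is converted in the flask into the Weinreb amide by LiN(OMe)Me, and the α-lithiated sulfone then attacks through the sulfonyl-bearing carbon only (no allylic transposition), the chelated tetrahedral intermediate blocking both over-addition and conjugate addition (acyl substitution of a Weinreb amide by a sulfonyl carbanion).

Step 11
Reactants: 19 β-keto sulfone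
Product: 20 (3E,7E)-1-[(1R,2S,6S)-5-[(2Z)-1-{[tert-butyl(diphenyl)silyl]oxy}propan-2-ylidene]-2-hydroxy-6-(3-hydroxypropyl)-1,2-dimethylcyclohexyl]-4,8,12-trimethyltrideca-3,7,11-trien-5-one
Conditions: SmI2 (2.5 equiv), THF–MeOH, −78 °C
Reagents that add atoms: none
Why: single-electron reduction cleaves the C–S bond α to the ketone far faster than it touches the enone, and kinetic α-protonation of the resulting dienolate keeps the C18=C19 olefin E and out of conjugation (reductive desulfonylation of a β-keto sulfone).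

Step 12
Reactants: 20 enone diol; 21 stearoyl chloride
Product: 22 3-[(1S,2R,3S)-6-[(2Z)-1-{[tert-butyl(diphenyl)silyl]oxy}propan-2-ylidene]-3-hydroxy-2,3-dimethyl-2-[(3E,7E)-4,8,12-trimethyl-5-oxotrideca-3,7,11-trien-1-yl]cyclohexyl]propyl octadecanoate
Conditions: 21 (1.1 equiv), pyridine, CH2Cl2, 0 °C
Reagents that add atoms: none
Why: the C3 hydroxyl is the only primary alcohol and the tertiary C10 alcohol does not acylate under these conditions.

Step 13
Reactants: 22 stearate enone
Product: 23 (16R)-allylic alcohol of 22 (C16 ketone reduced; iridal locants 2Z,6S,10S,11R,14E,16R,18E; C1 silyl ether retained)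
Conditions: (S)-Me-CBS oxazaborolidine (C18H20BNO, 20 mol %), catecholborane, PhMe, −78 °C
Reagents that add atoms: none
Why: Corey–Bakshi–Shibata reduction in which the α-methyl alkenyl group is the large substituent, so the (S)-catalyst gives the (16R)-alcohol, and catecholborane at −78 °C leaves the olefins and the stearate untouched.

Step 14
Reactants: 23 (16R)-allylic alcohol silyl ether
Product: 24 3-[(1S,2R,3S,6Z)-3-hydroxy-2-[(3E,5R,7E)-5-hydroxy-4,8,12-trimethyltrideca-3,7,11-trien-1-yl]-6-(1-hydroxypropan-2-ylidene)-2,3-dimethylcyclohexyl]propyl octadecanoate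
Conditions: HF·pyridine, pyridine, THF, 0 → 25 °C
Reagents that add atoms: none
Why: buffered fluoride cleaves the silyl ether without harming the ester or ionizing the two allylic alcohols.

Step 15
Reactants: 24 C1 allylic alcohol
Product: 25 3-[(1S,2R,3S,6Z)-3-hydroxy-2-[(3E,5R,7E)-5-hydroxy-4,8,12-trimethyltrideca-3,7,11-trien-1-yl]-2,3-dimethyl-6-(1-oxopropan-2-ylidene)cyclohexyl]propyl octadecanoate (target)
Conditions: TEMPO (C9H18NO, 10 mol %), PhI(OAc)2 (1.1 equiv), CH2Cl2, 25 °C
Reagents that add atoms: none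
Why: oxoammonium oxidation is selective for the primary allylic alcohol over the secondary C16 and tertiary C10 alcohols and is neutral, so the Z-enal geometry and the γ-stereocentre C6 are not disturbed.

## Compound list

1 | (2E,6E)-farnesyl bromide | BrC/C=C(\C)CC/C=C(\C)CCC=C(C)C | starting material
2 | acetaldehyde N,N-dimethylhydrazone | C/C=N/N(C)C | starting material
3 | (4E,8E)-5,9,13-trimethyltetradeca-4,8,12-trienal N,N-dimethylhydrazone | CN(C)/N=C/CC/C=C(\C)CC/C=C(\C)CCC=C(C)C | intermediate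
4 | (4E,8E)-5,9,13-trimethyltetradeca-4,8,12-trienal | O=CCC/C=C(\C)CC/C=C(\C)CCC=C(C)C | intermediate
5 | ethyl 2-(triphenylphosphoranylidene)propanoate | CCOC(=O)C(C)=P(c1ccccc1)(c1ccccc1)c1ccccc1 | starting material
6 | ethyl (2E,6E,10E)-2,7,11,15-tetramethylhexadeca-2,6,10,14-tetraenoate | CCOC(=O)/C(C)=C/CC/C=C(\C)CC/C=C(\C)CCC=C(C)C | intermediate
7 | ethyl (2E,6E,10E,14E)-16-hydroxy-2,7,11,15-tetramethylhexadeca-2,6,10,14-tetraenoate | CCOC(=O)/C(C)=C/CC/C=C(\C)CC/C=C(\C)CC/C=C(\C)CO | intermediate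
8 | ethyl (2E,6E,10E)-13-[(2R,3R)-3-(hydroxymethyl)-3-methyloxiran-2-yl]-2,7,11-trimethyltrideca-2,6,10-trienoate | CCOC(=O)/C(C)=C/CC/C=C(\C)CC/C=C(\C)CC[C@H]1O[C@]1(C)CO | intermediate
9 | tert-butyldiphenylsilyl ether of 8 | CCOC(=O)/C(C)=C/CC/C=C(\C)CC/C=C(\C)CC[C@H]1O[C@]1(C)CO[Si](c2ccccc2)(c2ccccc2)C(C)(C)C | intermediate
10 | exocyclic 8(12)-olefin isomer of 11 (trans-decalin, 9-H on the face opposite the C10 methyl; formed together with the 7-ene) | C[C@@]12CC[C@@H](O)[C@](C)(CO[Si](c3ccccc3)(c3ccccc3)C(C)(C)C)[C@H]1CCC(=C)[C@H]2CC/C=C(\C)C(=O)OCC | intermediate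
11 | ethyl (2E)-5-[(4aS,5S,6R,8aR)-5-{[tert-butyl(diphenyl)silyl]oxymethyl}-6-hydroxy-2,5,8a-trimethyl-3,4,4a,5,6,7,8,8a-octahydronaphthalen-1-yl]-2-methylpent-2-enoate (drimane locants 3R,4S,5S,10R; 8-ene) | C[C@@]12CC[C@@H](O)[C@](C)(CO[Si](c3ccccc3)(c3ccccc3)C(C)(C)C)[C@H]1CCC(C)=C2CC/C=C(\C)C(=O)OCC | intermediate
12 | 8,9-epoxide of 11, oxirane oxygen anti to the C10 methyl (drimane locants 3R,4S,5R,8S,9R,10R) | C[C@@]12CC[C@@H](O)[C@](C)(CO[Si](c4ccccc4)(c4ccccc4)C(C)(C)C)[C@H]1CC[C@]3(C)O[C@]23CC/C=C(\C)C(=O)OCC | intermediate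
13 | ethyl (2E)-5-[(1R,2S,6S)-5-[(2Z)-1-{[tert-butyl(diphenyl)silyl]oxy}propan-2-ylidene]-2-hydroxy-1,2-dimethyl-6-(3-oxopropyl)cyclohexyl]-2-methylpent-2-enoate | O=CCC[C@H]1/C(=C(/C)CO[Si](c2ccccc2)(c2ccccc2)C(C)(C)C)CC[C@](C)(O)[C@]1(C)CC/C=C(\C)C(=O)OCC | intermediate
14 | ethyl (2E)-5-[(1R,2S,6S)-5-[(2Z)-1-{[tert-butyl(diphenyl)silyl]oxy}propan-2-ylidene]-2-hydroxy-6-(3-hydroxypropyl)-1,2-dimethylcyclohexyl]-2-methylpent-2-enoate | OCCC[C@H]1/C(=C(/C)CO[Si](c2ccccc2)(c2ccccc2)C(C)(C)C)CC[C@](C)(O)[C@]1(C)CC/C=C(\C)C(=O)OCC | intermediate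
15 | geranyl bromide | BrC/C=C(\C)CCC=C(C)C | starting material
16 | sodium benzenesulfinate | [Na+].[O-]S(=O)c1ccccc1 | starting material
17 | geranyl phenyl sulfone | O=S(=O)(C/C=C(\C)CCC=C(C)C)c1ccccc1 | intermediate
18 | N-methoxy-N-methyl amide corresponding to ester 14 | OCCC[C@H]1/C(=C(/C)CO[Si](c2ccccc2)(c2ccccc2)C(C)(C)C)CC[C@](C)(O)[C@]1(C)CC/C=C(\C)C(=O)N(C)OC | intermediate
19 | (3E,7E)-1-[(1R,2S,6S)-5-[(2Z)-1-{[tert-butyl(diphenyl)silyl]oxy}propan-2-ylidene]-2-hydroxy-6-(3-hydroxypropyl)-1,2-dimethylcyclohexyl]-4,8,12-trimethyl-6-(phenylsulfonyl)trideca-3,7,11-trien-5-one (C17 epimers) | OCCC[C@H]1/C(=C(/C)CO[Si](c2ccccc2)(c2ccccc2)C(C)(C)C)CC[C@](C)(O)[C@]1(C)CC/C=C(\C)C(=O)C(/C=C(\C)CCC=C(C)C)S(=O)(=O)c2ccccc2 | intermediate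
20 | (3E,7E)-1-[(1R,2S,6S)-5-[(2Z)-1-{[tert-butyl(diphenyl)silyl]oxy}propan-2-ylidene]-2-hydroxy-6-(3-hydroxypropyl)-1,2-dimethylcyclohexyl]-4,8,12-trimethyltrideca-3,7,11-trien-5-one | OCCC[C@H]1/C(=C(/C)CO[Si](c2ccccc2)(c2ccccc2)C(C)(C)C)CC[C@](C)(O)[C@]1(C)CC/C=C(\C)C(=O)C/C=C(\C)CCC=C(C)C | intermediate
21 | stearoyl chloride (octadecanoyl chloride) | CCCCCCCCCCCCCCCCCC(Cl)=O | starting material
22 | 3-[(1S,2R,3S)-6-[(2Z)-1-{[tert-butyl(diphenyl)silyl]oxy}propan-2-ylidene]-3-hydroxy-2,3-dimethyl-2-[(3E,7E)-4,8,12-trimethyl-5-oxotrideca-3,7,11-trien-1-yl]cyclohexyl]propyl octadecanoate | CCCCCCCCCCCCCCCCCC(=O)OCCC[C@H]1/C(=C(/C)CO[Si](c2ccccc2)(c2ccccc2)C(C)(C)C)CC[C@](C)(O)[C@]1(C)CC/C=C(\C)C(=O)C/C=C(\C)CCC=C(C)C | intermediate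
23 | 3-[(1S,2R,3S)-6-[(2Z)-1-{[tert-butyl(diphenyl)silyl]oxy}propan-2-ylidene]-3-hydroxy-2-[(3E,5R,7E)-5-hydroxy-4,8,12-trimethyltrideca-3,7,11-trien-1-yl]-2,3-dimethylcyclohexyl]propyl octadecanoate | CCCCCCCCCCCCCCCCCC(=O)OCCC[C@H]1/C(=C(/C)CO[Si](c2ccccc2)(c2ccccc2)C(C)(C)C)CC[C@](C)(O)[C@]1(C)CC/C=C(\C)[C@H](O)C/C=C(\C)CCC=C(C)C | intermediate
24 | 3-[(1S,2R,3S,6Z)-3-hydroxy-2-[(3E,5R,7E)-5-hydroxy-4,8,12-trimethyltrideca-3,7,11-trien-1-yl]-6-(1-hydroxypropan-2-ylidene)-2,3-dimethylcyclohexyl]propyl octadecanoate | CCCCCCCCCCCCCCCCCC(=O)OCCC[C@H]1/C(=C(/C)CO)CC[C@](C)(O)[C@]1(C)CC/C=C(\C)[C@H](O)C/C=C(\C)CCC=C(C)C | intermediate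
25 | 3-[(1S,2R,3S,6Z)-3-hydroxy-2-[(3E,5R,7E)-5-hydroxy-4,8,12-trimethyltrideca-3,7,11-trien-1-yl]-2,3-dimethyl-6-(1-oxopropan-2-ylidene)cyclohexyl]propyl octadecanoate; iridal locants 2Z,6S,10S,11R,14E,16R,18E | CCCCCCCCCCCCCCCCCC(=O)OCCC[C@H]1/C(=C(/C)C=O)CC[C@](C)(O)[C@]1(C)CC/C=C(\C)[C@H](O)C/C=C(\C)CCC=C(C)C | target

## Step count and risks

Total steps: 15. Longest linear sequence: 14 (steps 1–8 and 10–15; step 9 is a one-step side branch).

Most likely to fail, first: step 8 (the rearrangement–fragmentation cascade). The competing paths are a Meinwald shift to an 8-ketone, proton loss from the cations, loss of the silyloxymethyl carbon instead of C3, and the wrong C2=C7 geometry.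

Second: step 6 (bicyclization and olefin equilibration). The α-silyloxymethyl group slows epoxide ionization, and the acid equilibration can over-run into hydride and methyl shifts with premature fragmentation through the free C3 hydroxyl. The fallback sets out from 10, now isolated as the kinetic olefin mixture, and comes back at 11. The C3 alcohol is oxidized with Dess–Martin periodinane to the kinetic-olefin 3-ketone F1, which cannot act as the electron donor for ring cleavage. The olefin is then equilibrated with HI in benzene at 80 °C to the tetrasubstituted-olefin 3-ketone F2. NaBH4 returns the equatorial C3 alcohol 11.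

Third: step 10 (amide formation and sulfone acylation in one flask on a diol). The fallback sets out from 14 and comes back at 19. i-Bu2AlH reduces the ester to the allylic alcohol triol F3. MnO2 oxidizes only the allylic alcohol to the enal F4. Lithiated 17 adds 1,2 to the aldehyde to give the β-hydroxy sulfone F5. A second MnO2 oxidation of the allylic carbinol gives 19; this replaces an acyl substitution by an aldehyde addition and re-oxidation.

## Further compounds

F1 | step 6 | 3-ketone of the kinetic exocyclic olefin 10 | C[C@@]12CCC(=O)[C@](C)(CO[Si](c3ccccc3)(c3ccccc3)C(C)(C)C)[C@H]1CCC(=C)[C@H]2CC/C=C(\C)C(=O)OCC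
F2 | step 6 | 3-ketone of the tetrasubstituted olefin 11 | C[C@@]12CCC(=O)[C@](C)(CO[Si](c3ccccc3)(c3ccccc3)C(C)(C)C)[C@H]1CCC(C)=C2CC/C=C(\C)C(=O)OCC
F3 | step 10 | allylic alcohol triol from reduction of the ester of 14 | OCCC[C@H]1/C(=C(/C)CO[Si](c2ccccc2)(c2ccccc2)C(C)(C)C)CC[C@](C)(O)[C@]1(C)CC/C=C(\C)CO
F4 | step 10 | C16 enal corresponding to 14 | OCCC[C@H]1/C(=C(/C)CO[Si](c2ccccc2)(c2ccccc2)C(C)(C)C)CC[C@](C)(O)[C@]1(C)CC/C=C(\C)C=O
F5 | step 10 | β-hydroxy sulfone (C16 carbinol, C17 phenylsulfonyl; epimers at C16 and C17) | OCCC[C@H]1/C(=C(/C)CO[Si](c2ccccc2)(c2ccccc2)C(C)(C)C)CC[C@](C)(O)[C@]1(C)CC/C=C(\C)C(O)C(/C=C(\C)CCC=C(C)C)S(=O)(=O)c2ccccc2
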